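**Plan**

1. Retrosynthesis: the aryl ether bond O1–C2 is cut first (it is re-formed last by Mitsunobu closure after C2 has been reduced). At the lactone oxidation level the acyl bond O1–C2 and the bond C3–C4 are then cut together, which separates a ring A piece from a ring B piece.
2. Enabling feature (isoflavan numbering: ring C = O1, C2, C3, C4; ring A = C4a–C8a; ring B = C1'–C6'): C4 is a benzylic CH2 ortho to O1 and para to the C7 oxygen, so it is the exocyclic carbon of a latent ring A ortho-quinone methide. C3 carries ring B and is the alpha carbon of an arylacetic acid whose carboxyl carbon is C2.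
3. Ring A piece: resorcinol, iodination at the future C8, Heck coupling and hydrogenation for the 3-hydroxy-3-methylbutyl chain, monosilylation, ortho-formylation (brings in C4), reduction, sulfone.
4. Ring B piece: 2,4-dihydroxybenzaldehyde, 4-O-prenylation, Claisen rearrangement to the C5' 1,1-dimethylallyl group, silylation, one-carbon homologation to the arylacetic acid, pentafluorophenyl ester.
5. Forward order: one catalytic step joins the two arenes and closes ring C as a 3-arylchroman-2-one; the lactone is reduced open, ring C is reclosed as the chroman, and fluoride frees the three phenols.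
6. Stereochemistry: C3 is the only stereocentre; it is set as (R) by a chiral isothiourea in the annulation and is not touched afterwards.

Key step: step 16

Remark 1: the tertiary alcohol of the side chain is carried unprotected from step 2 to the end; being tertiary it is expected to resist silylation by R3SiCl/imidazole, acylation by the acyl ammonium ion and Mitsunobu activation.
Remark 2: the sense of induction in step 16 is derived from the accepted transition-state model for isothiourea-bound (Z)-enolates; should the lactone prove to be the (3S) antipode, the (2R,3S) catalyst is used and nothing else changes.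
Abbreviations: TIPS = triisopropylsilyl, TBS = tert-butyldimethylsilyl.

**Route**

Step 1
Reactants: 1 resorcinol
Product: 2 2-iodobenzene-1,3-diol
Conditions: I2, NaHCO3, H2O, 0 °C to rt
Reagents that add atoms: iodine, II
Why: Electrophilic aromatic iodination of the resorcinol anion in water goes to the doubly activated carbon between the two oxygens, a standard preparation of this iodide.

Step 2
Reactants: 2 2-iodobenzene-1,3-diol; 3 2-methylbut-3-en-2-ol
Product: 4 2-[(1E)-3-hydroxy-3-methylbut-1-en-1-yl]benzene-1,3-diol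
Conditions: Pd(OAc)2 (5 mol %), Bu4NCl, NaHCO3, DMF, 70 °C
Reagents that add atoms: none
Why: Heck reaction under ligand-free phase-transfer conditions, in which the aryl group adds to the terminal alkene carbon and beta-hydride elimination can only use the benzylic hydrogens because the carbinol carbon has none, so the (E)-styrenyl tertiary alcohol should be the single coupling product.

Step 3
Reactants: 4 2-[(1E)-3-hydroxy-3-methylbut-1-en-1-yl]benzene-1,3-diol
Product: 5 2-(3-hydroxy-3-methylbutyl)benzene-1,3-diol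
Conditions: H2 (1 atm), Pd/C (10% palladium on carbon), EtOAc, rt
Reagents that add atoms: none
Why: Heterogeneous catalytic hydrogenation saturates the disubstituted alkene under neutral conditions, which avoids the acid-induced cyclisation of the allylic or tertiary alcohol onto a neighbouring phenol.

Step 4
Reactants: 5 2-(3-hydroxy-3-methylbutyl)benzene-1,3-diol
Product: 6 2-(3-hydroxy-3-methylbutyl)-3-(triisopropylsilyloxy)phenol
Conditions: TIPSCl (1.0 equiv), imidazole, DMF, 0 °C to rt
Reagents that add atoms: triisopropylsilyl chloride, CC(C)[Si](Cl)(C(C)C)C(C)C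
Why: Statistical monosilylation of one of two equivalent phenols with one equivalent of a bulky chlorosilane leaves the hindered tertiary alcohol untouched, and the unreacted diol and the bis-silyl ether can be recycled.

Step 5
Reactants: 6 2-(3-hydroxy-3-methylbutyl)-3-(triisopropylsilyloxy)phenol
Product: 7 2-hydroxy-3-(3-hydroxy-3-methylbutyl)-4-(triisopropylsilyloxy)benzaldehyde
Conditions: MgCl2, Et3N, (CH2O)n, MeCN, reflux
Reagents that add atoms: paraformaldehyde (formaldehyde unit), C=O
Why: Casnati–Skattebøl ortho-formylation, in which the magnesium phenoxide delivers formaldehyde to the only free ortho position (also para to the silyloxy group) and a second equivalent of formaldehyde accepts hydride to bring the new carbon to the aldehyde level.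

Step 6
Reactants: 7 2-hydroxy-3-(3-hydroxy-3-methylbutyl)-4-(triisopropylsilyloxy)benzaldehyde
Product: 8 6-(hydroxymethyl)-2-(3-hydroxy-3-methylbutyl)-3-(triisopropylsilyloxy)phenol
Conditions: NaBH4, THF/MeOH, 0 °C
Reagents that add atoms: none
Why: Borohydride reduction of the aldehyde gives the salicyl alcohol without affecting the aryl silyl ether, and the acid-sensitive product is used without chromatography.

Step 7
Reactants: 8 6-(hydroxymethyl)-2-(3-hydroxy-3-methylbutyl)-3-(triisopropylsilyloxy)phenol
Product: 9 2-(3-hydroxy-3-methylbutyl)-6-[(4-methylphenyl)sulfonylmethyl]-3-(triisopropylsilyloxy)phenol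
Conditions: 4-MeC6H4SO2Na, AcOH/H2O, 40 °C
Reagents that add atoms: sodium 4-methylbenzenesulfinate, Cc1ccc(cc1)S(=O)[O-].[Na+]
Why: SN1-type substitution in which the benzylic cation, stabilised by the ortho hydroxyl and para silyloxy groups, is captured at sulfur by the sulfinate to give the bench-stable benzylic sulfone under acidity too weak to ionise the tertiary alcohol.

Step 8
Reactants: 10 2,4-dihydroxybenzaldehyde; 11 1-bromo-3-methylbut-2-ene
Product: 12 2-hydroxy-4-[(3-methylbut-2-en-1-yl)oxy]benzaldehyde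
Conditions: K2CO3, acetone, rt to 40 °C
Reagents that add atoms: none
Why: Williamson etherification is selective for the 4-hydroxyl because the 2-hydroxyl is tied up in a hydrogen bond to the aldehyde and is less acidic.

Step 9
Reactants: 12 2-hydroxy-4-[(3-methylbut-2-en-1-yl)oxy]benzaldehyde
Product: 13 4-[(3-methylbut-2-en-1-yl)oxy]-2-(triisopropylsilyloxy)benzaldehyde
Conditions: TIPSOTf, 2,6-lutidine, CH2Cl2, 0 °C
Reagents that add atoms: triisopropylsilyl trifluoromethanesulfonate, CC(C)[Si](OS(=O)(=O)C(F)(F)F)(C(C)C)C(C)C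
Why: Silylation of the chelated phenol with a silyl triflate and a hindered base installs a heat-stable bulky group that shields C3 in the following rearrangement.

Step 10
Reactants: 13 4-[(3-methylbut-2-en-1-yl)oxy]-2-(triisopropylsilyloxy)benzaldehyde
Product: 14 4-hydroxy-5-(2-methylbut-3-en-2-yl)-2-(triisopropylsilyloxy)benzaldehyde
Conditions: PhNEt2, 190–200 °C, sealed tube, degassed
Reagents that add atoms: none
Why: Aromatic Claisen rearrangement ([3,3]-sigmatropic shift with allyl inversion, then tautomerisation) should deliver the 1,1-dimethylallyl group to C5 because C3 is flanked by the silyloxy group and the ether oxygen, as in the analogous 2-alkoxy-4-prenyloxybenzaldehydes.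

Step 11
Reactants: 14 4-hydroxy-5-(2-methylbut-3-en-2-yl)-2-(triisopropylsilyloxy)benzaldehyde
Product: 15 4-(tert-butyldimethylsilyloxy)-5-(2-methylbut-3-en-2-yl)-2-(triisopropylsilyloxy)benzaldehyde
Conditions: TBSOTf, 2,6-lutidine, CH2Cl2, 0 °C to rt
Reagents that add atoms: tert-butyldimethylsilyl trifluoromethanesulfonate, CC(C)(C)[Si](C)(C)OS(=O)(=O)C(F)(F)F
Why: The hindered but acidic 4-phenol is silylated by the reactive silyl triflate, so that O1 of ring A will be the only free phenol in the later Mitsunobu closure.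

Step 12
Reactants: 15 4-(tert-butyldimethylsilyloxy)-5-(2-methylbut-3-en-2-yl)-2-(triisopropylsilyloxy)benzaldehyde
Product: 16 tert-butyl[5-(2-methoxyethenyl)-2-(2-methylbut-3-en-2-yl)-4-(triisopropylsilyloxy)phenoxy]dimethylsilane (E/Z mixture)
Conditions: Ph3P(CH2OMe)Cl, NaN(SiMe3)2, THF, 0 °C; then 15, −78 °C to rt
Reagents that add atoms: (methoxymethyl)triphenylphosphonium chloride, COC[P+](c1ccccc1)(c1ccccc1)c1ccccc1.[Cl-]
Why: Wittig olefination with the methoxymethylene ylide converts the aldehyde into the homologous enol ether, both geometric isomers of which converge in the next step.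

Step 13
Reactants: 16 tert-butyl[5-(2-methoxyethenyl)-2-(2-methylbut-3-en-2-yl)-4-(triisopropylsilyloxy)phenoxy]dimethylsilane
Product: 17 2-[4-(tert-butyldimethylsilyloxy)-5-(2-methylbut-3-en-2-yl)-2-(triisopropylsilyloxy)phenyl]acetaldehyde
Conditions: 2 M HCl, THF, rt to 40 °C
Reagents that add atoms: water, O
Why: Acid hydrolysis of the enol ether (C-protonation, hydration of the oxocarbenium ion, loss of methanol) gives the arylacetaldehyde while the hindered aryl silyl ethers, which cleave only slowly in dilute acid, should remain.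

Step 14
Reactants: 17 2-[4-(tert-butyldimethylsilyloxy)-5-(2-methylbut-3-en-2-yl)-2-(triisopropylsilyloxy)phenyl]acetaldehyde
Product: 18 2-[4-(tert-butyldimethylsilyloxy)-5-(2-methylbut-3-en-2-yl)-2-(triisopropylsilyloxy)phenyl]acetic acid
Conditions: NaClO2, NaH2PO4, 2-methylbut-2-ene, t-BuOH/H2O, 0 °C to rt
Reagents that add atoms: sodium chlorite, [Na+].[O-]Cl=O
Why: Pinnick oxidation with an alkene scavenger for hypochlorous acid oxidises the crude aldehyde to the acid without touching the vinyl group or the electron-rich ring.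

Step 15
Reactants: 18 2-[4-(tert-butyldimethylsilyloxy)-5-(2-methylbut-3-en-2-yl)-2-(triisopropylsilyloxy)phenyl]acetic acid
Product: 19 pentafluorophenyl 2-[4-(tert-butyldimethylsilyloxy)-5-(2-methylbut-3-en-2-yl)-2-(triisopropylsilyloxy)phenyl]acetate
Conditions: C6F5OH, dicyclohexylcarbodiimide, CH2Cl2, 0 °C to rt
Reagents that add atoms: pentafluorophenol, Oc1c(F)c(F)c(F)c(F)c1F
Why: Carbodiimide-mediated esterification gives the isolable pentafluorophenyl ester, which acylates isothioureas readily and releases an aryloxide base.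

Step 16
Reactants: 9 2-(3-hydroxy-3-methylbutyl)-6-[(4-methylphenyl)sulfonylmethyl]-3-(triisopropylsilyloxy)phenol; 19 pentafluorophenyl 2-[4-(tert-butyldimethylsilyloxy)-5-(2-methylbut-3-en-2-yl)-2-(triisopropylsilyloxy)phenyl]acetate
Product: 21 (3R)-3-[4-(tert-butyldimethylsilyloxy)-5-(2-methylbut-3-en-2-yl)-2-(triisopropylsilyloxy)phenyl]-8-(3-hydroxy-3-methylbutyl)-7-(triisopropylsilyloxy)chroman-2-one, via ortho-quinone methide 20 (not isolated)
Conditions: 19 (1.3 equiv), (2S,3R)-3-isopropyl-2-phenyl-3,4-dihydro-2H-benzo[4,5]thiazolo[3,2-a]pyrimidine (HyperBTM, 10 mol %), Cs2CO3, CH2Cl2, 0 °C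
Reagents that add atoms: none
Why: The isothiourea is acylated by the pentafluorophenyl ester and the acyl ammonium ion is deprotonated to a (Z)-ammonium enolate held planar by an O···S contact, while the cesium phenoxide of 9 expels sulfinate to give methide 20 in low stationary concentration. Michael addition of the enolate carbon (C3) to the unsubstituted methide carbon (C4) re-aromatises ring A, and the phenoxide O1 then closes ring C by 6-exo-trig acyl substitution at the acyl ammonium carbon (C2), which releases the catalyst. The closest known reaction type is the isothiourea-catalysed Michael addition–lactonisation of arylacetic ester enolates with ortho-quinone methides generated in situ from 2-(sulfonylmethyl)phenols. C3 is the only new stereocentre and is controlled by the catalyst, whose pseudoaxial phenyl group next to the acylated nitrogen shields one enolate face, so that with the (2S,3R) catalyst the methide should add to the Re face of the enolate carbon, which corresponds to (3R). The step needs C–C bond formation to win over O-acylation of the phenoxide and over self-condensation of the methide, which the easy sulfinate loss from the para-silyloxy-activated phenoxide, the heterogeneous base and the excess of ester are meant to secure, while the tertiary alcohol is too hindered to be acylated and too remote from C4 to add to the methide. The alpha-aryl lactone is kept at 0 °C and reduced without delay so that the base cannot epimerise C3.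

Step 17
Reactants: 21 (3R)-3-[4-(tert-butyldimethylsilyloxy)-5-(2-methylbut-3-en-2-yl)-2-(triisopropylsilyloxy)phenyl]-8-(3-hydroxy-3-methylbutyl)-7-(triisopropylsilyloxy)chroman-2-one
Product: 22 (2R)-2-[4-(tert-butyldimethylsilyloxy)-5-(2-methylbut-3-en-2-yl)-2-(triisopropylsilyloxy)phenyl]-3-[2-hydroxy-3-(3-hydroxy-3-methylbutyl)-4-(triisopropylsilyloxy)phenyl]propan-1-ol
Conditions: LiBH4, THF, 0 °C
Reagents that add atoms: none
Why: Hydride reduction of the aryl lactone, an activated ester, opens ring C to the phenol and the primary alcohol faster than enolisation can occur, after which C3 is no longer alpha to a carbonyl group and is configurationally secure.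

Step 18
Reactants: 22 (2R)-2-[4-(tert-butyldimethylsilyloxy)-5-(2-methylbut-3-en-2-yl)-2-(triisopropylsilyloxy)phenyl]-3-[2-hydroxy-3-(3-hydroxy-3-methylbutyl)-4-(triisopropylsilyloxy)phenyl]propan-1-ol
Product: 23 4-[(3R)-3-[4-(tert-butyldimethylsilyloxy)-5-(2-methylbut-3-en-2-yl)-2-(triisopropylsilyloxy)phenyl]-7-(triisopropylsilyloxy)chroman-8-yl]-2-methylbutan-2-ol
Conditions: PPh3, diisopropyl azodicarboxylate, THF, 0 °C to rt
Reagents that add atoms: none
Why: Mitsunobu etherification in which the primary alcohol is activated and displaced by the only free phenol in a 6-exo-tet closure that does not involve the stereocentre, the tertiary alcohol being inert and the 2'-oxygen being blocked against the competing five-ring closure.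

Step 19
Reactants: 23 4-[(3R)-3-[4-(tert-butyldimethylsilyloxy)-5-(2-methylbut-3-en-2-yl)-2-(triisopropylsilyloxy)phenyl]-7-(triisopropylsilyloxy)chroman-8-yl]-2-methylbutan-2-ol
Product: 24 4-[(3R)-7-hydroxy-8-(3-hydroxy-3-methylbutyl)chroman-3-yl]-6-(2-methylbut-3-en-2-yl)benzene-1,3-diol (CNP0420388.1)
Conditions: Bu4NF, AcOH, THF, 0 °C to rt
Reagents that add atoms: none
Why: Fluoride-induced desilylation cleaves the three aryl silyl ethers, and the acetic acid buffer keeps the electron-rich phenols protonated while remaining too weak to cyclise the tertiary alcohol or the dimethylallyl group onto a neighbouring phenol.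

**Compound list**

1 | resorcinol (benzene-1,3-diol) | Oc1cccc(O)c1 | starting material
2 | 2-iodobenzene-1,3-diol | Oc1cccc(O)c1I | intermediate
3 | 2-methylbut-3-en-2-ol | C=CC(C)(C)O | starting material
4 | 2-[(1E)-3-hydroxy-3-methylbut-1-en-1-yl]benzene-1,3-diol | CC(C)(O)/C=C/c1c(O)cccc1O | intermediate
5 | 2-(3-hydroxy-3-methylbutyl)benzene-1,3-diol | CC(C)(O)CCc1c(O)cccc1O | intermediate
6 | 2-(3-hydroxy-3-methylbutyl)-3-(triisopropylsilyloxy)phenol | CC(C)(O)CCc1c(O)cccc1O[Si](C(C)C)(C(C)C)C(C)C | intermediate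
7 | 2-hydroxy-3-(3-hydroxy-3-methylbutyl)-4-(triisopropylsilyloxy)benzaldehyde | O=Cc1ccc(O[Si](C(C)C)(C(C)C)C(C)C)c(CCC(C)(C)O)c1O | intermediate
8 | 6-(hydroxymethyl)-2-(3-hydroxy-3-methylbutyl)-3-(triisopropylsilyloxy)phenol | OCc1ccc(O[Si](C(C)C)(C(C)C)C(C)C)c(CCC(C)(C)O)c1O | intermediate
9 | 2-(3-hydroxy-3-methylbutyl)-6-[(4-methylphenyl)sulfonylmethyl]-3-(triisopropylsilyloxy)phenol | Cc1ccc(cc1)S(=O)(=O)Cc1ccc(O[Si](C(C)C)(C(C)C)C(C)C)c(CCC(C)(C)O)c1O | intermediate
10 | 2,4-dihydroxybenzaldehyde | O=Cc1ccc(O)cc1O | starting material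
11 | 1-bromo-3-methylbut-2-ene | CC(C)=CCBr | starting material
12 | 2-hydroxy-4-[(3-methylbut-2-en-1-yl)oxy]benzaldehyde | CC(C)=CCOc1ccc(C=O)c(O)c1 | intermediate
13 | 4-[(3-methylbut-2-en-1-yl)oxy]-2-(triisopropylsilyloxy)benzaldehyde | CC(C)=CCOc1ccc(C=O)c(O[Si](C(C)C)(C(C)C)C(C)C)c1 | intermediate
14 | 4-hydroxy-5-(2-methylbut-3-en-2-yl)-2-(triisopropylsilyloxy)benzaldehyde | C=CC(C)(C)c1cc(C=O)c(O[Si](C(C)C)(C(C)C)C(C)C)cc1O | intermediate
15 | 4-(tert-butyldimethylsilyloxy)-5-(2-methylbut-3-en-2-yl)-2-(triisopropylsilyloxy)benzaldehyde | C=CC(C)(C)c1cc(C=O)c(O[Si](C(C)C)(C(C)C)C(C)C)cc1O[Si](C)(C)C(C)(C)C | intermediate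
16 | tert-butyl[5-(2-methoxyethenyl)-2-(2-methylbut-3-en-2-yl)-4-(triisopropylsilyloxy)phenoxy]dimethylsilane (E/Z mixture) | C=CC(C)(C)c1cc(C=COC)c(O[Si](C(C)C)(C(C)C)C(C)C)cc1O[Si](C)(C)C(C)(C)C | intermediate
17 | 2-[4-(tert-butyldimethylsilyloxy)-5-(2-methylbut-3-en-2-yl)-2-(triisopropylsilyloxy)phenyl]acetaldehyde | C=CC(C)(C)c1cc(CC=O)c(O[Si](C(C)C)(C(C)C)C(C)C)cc1O[Si](C)(C)C(C)(C)C | intermediate
18 | 2-[4-(tert-butyldimethylsilyloxy)-5-(2-methylbut-3-en-2-yl)-2-(triisopropylsilyloxy)phenyl]acetic acid | C=CC(C)(C)c1cc(CC(=O)O)c(O[Si](C(C)C)(C(C)C)C(C)C)cc1O[Si](C)(C)C(C)(C)C | intermediate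
19 | pentafluorophenyl 2-[4-(tert-butyldimethylsilyloxy)-5-(2-methylbut-3-en-2-yl)-2-(triisopropylsilyloxy)phenyl]acetate | C=CC(C)(C)c1cc(CC(=O)Oc2c(F)c(F)c(F)c(F)c2F)c(O[Si](C(C)C)(C(C)C)C(C)C)cc1O[Si](C)(C)C(C)(C)C | intermediate
20 | 2-(3-hydroxy-3-methylbutyl)-6-methylidene-3-(triisopropylsilyloxy)cyclohexa-2,4-dien-1-one (ring A ortho-quinone methide) | C=C1C=CC(O[Si](C(C)C)(C(C)C)C(C)C)=C(CCC(C)(C)O)C1=O | intermediate (not isolated)
21 | (3R)-3-[4-(tert-butyldimethylsilyloxy)-5-(2-methylbut-3-en-2-yl)-2-(triisopropylsilyloxy)phenyl]-8-(3-hydroxy-3-methylbutyl)-7-(triisopropylsilyloxy)chroman-2-one | C=CC(C)(C)c1cc([C@@H]2C(=O)Oc3c(ccc(O[Si](C(C)C)(C(C)C)C(C)C)c3CCC(C)(C)O)C2)c(O[Si](C(C)C)(C(C)C)C(C)C)cc1O[Si](C)(C)C(C)(C)C | intermediate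
22 | (2R)-2-[4-(tert-butyldimethylsilyloxy)-5-(2-methylbut-3-en-2-yl)-2-(triisopropylsilyloxy)phenyl]-3-[2-hydroxy-3-(3-hydroxy-3-methylbutyl)-4-(triisopropylsilyloxy)phenyl]propan-1-ol | C=CC(C)(C)c1cc([C@H](CO)Cc2ccc(O[Si](C(C)C)(C(C)C)C(C)C)c(CCC(C)(C)O)c2O)c(O[Si](C(C)C)(C(C)C)C(C)C)cc1O[Si](C)(C)C(C)(C)C | intermediate
23 | 4-[(3R)-3-[4-(tert-butyldimethylsilyloxy)-5-(2-methylbut-3-en-2-yl)-2-(triisopropylsilyloxy)phenyl]-7-(triisopropylsilyloxy)chroman-8-yl]-2-methylbutan-2-ol | C=CC(C)(C)c1cc([C@@H]2COc3c(ccc(O[Si](C(C)C)(C(C)C)C(C)C)c3CCC(C)(C)O)C2)c(O[Si](C(C)C)(C(C)C)C(C)C)cc1O[Si](C)(C)C(C)(C)C | intermediate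
24 | 4-[(3R)-7-hydroxy-8-(3-hydroxy-3-methylbutyl)chroman-3-yl]-6-(2-methylbut-3-en-2-yl)benzene-1,3-diol | C=CC(C)(C)c1cc([C@@H]2COc3c(ccc(O)c3CCC(C)(C)O)C2)c(O)cc1O | target

**Step count and risks**

Total: 19 steps. Longest linear sequence: 12 steps (steps 8–19, from 2,4-dihydroxybenzaldehyde 10); the ring A branch (steps 1–7) joins at step 16.

Steps most likely to fail:

1. Step 16 (annulation). The methide has an unsubstituted terminus and may oligomerise or be recaptured before it meets the enolate. The phenoxide of 9 may be O-acylated by the active ester before it loses sulfinate. The ortho silyloxy group may erode the facial selectivity, and the alpha-aryl lactone may enolise under the base and lose enantiopurity.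
Fallback (auxiliary-controlled enolate alkylation, known chemistry): it sets out from acid 18 and aldehyde 7 and returns at diol 22, so steps 6, 7, 15, 16 and 17 are not needed. Acid 18 is activated as its pivaloyl mixed anhydride (t-BuCOCl, Et3N, THF, −20 °C) and acylates lithiated (4R)-4-benzyl-1,3-oxazolidin-2-one to give the N-arylacetyl oxazolidinone F1. Aldehyde 7 is O-allylated at the phenol (allyl bromide, K2CO3, acetone) to the allyl ether aldehyde F2 and reduced with NaBH4 to the benzylic alcohol F3. An Appel reaction (CBr4, PPh3, CH2Cl2, 0 °C), in which the primary benzylic alcohol reacts far faster than the tertiary one, gives the benzylic bromide F4. The sodium enolate of F1 (NaN(SiMe3)2, THF, −78 °C) is a stabilised enolate that the tertiary alcohol should not quench; it is alkylated by F4 on the face away from the benzyl group of the auxiliary to give the (2R)-alkylated imide F5. LiBH4 (THF, 0 °C) removes the auxiliary reductively to give the allyl-protected primary alcohol F6, and Pd(PPh3)4 with morpholine cleaves the allyl aryl ether to give 22.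

2. Step 10 (Claisen rearrangement). Migration may go in part to C3, the prenyl group may be lost thermally as isoprene, and the ortho-dimethylallyl phenol may rearrange further or cyclise onto its own alkene at the temperature needed.
Fallback (gamma-selective allyl–aryl cross-coupling, known chemistry): it sets out from 10 and returns at 15, replacing steps 8–11. Bromination of 10 (Br2, AcOH) para to the 2-hydroxyl gives 5-bromo-2,4-dihydroxybenzaldehyde F7. The unchelated 4-hydroxyl is silylated (TBSCl, imidazole, CH2Cl2) to the mono-silyl ether F8, and the chelated 2-hydroxyl then with TIPSOTf and 2,6-lutidine to the bis-silyl ether bromide F9. Suzuki–Miyaura coupling of F9 with 4,4,5,5-tetramethyl-2-(3-methylbut-2-en-1-yl)-1,3,2-dioxaborolane (Pd(OAc)2, 1,1'-bis(di-tert-butylphosphino)ferrocene, K3PO4, THF/H2O, 40 °C) transfers the allyl group with allylic transposition and gives 15.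

3. Step 2 (Heck coupling on the unprotected iodoresorcinol). Oxidative addition to the electron-rich bis-phenoxide may be slow and give way to protodeiodination, and the allylic alcohol of the product may ionise and electrocyclise to a 2H-chromene.
Fallback (alkyne coupling on a protected iodide, known chemistry): it sets out from iodide 2 and returns at triol 5, replacing steps 2 and 3. Both phenols of 2 are silylated (TBSCl, imidazole, DMF) to the bis-silyl ether iodide F10, which cannot cyclise to a benzofuran. Sonogashira coupling with 2-methylbut-3-yn-2-ol (PdCl2(PPh3)2, CuI, Et3N, 60 °C) gives the arylalkynol F11. Hydrogenation (H2, Pd/C, EtOAc) saturates the triple bond to the bis-silyl ether of the triol F12, and Bu4NF/AcOH in THF then gives 5.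

Further compounds
F1 | step 16 | (4R)-4-benzyl-3-{2-[4-(tert-butyldimethylsilyloxy)-5-(2-methylbut-3-en-2-yl)-2-(triisopropylsilyloxy)phenyl]acetyl}-1,3-oxazolidin-2-one | C=CC(C)(C)c1cc(CC(=O)N2[C@H](Cc3ccccc3)COC2=O)c(O[Si](C(C)C)(C(C)C)C(C)C)cc1O[Si](C)(C)C(C)(C)C
F2 | step 16 | 3-(3-hydroxy-3-methylbutyl)-2-(prop-2-en-1-yloxy)-4-(triisopropylsilyloxy)benzaldehyde | C=CCOc1c(C=O)ccc(O[Si](C(C)C)(C(C)C)C(C)C)c1CCC(C)(C)O
F3 | step 16 | 4-[3-(hydroxymethyl)-2-(prop-2-en-1-yloxy)-6-(triisopropylsilyloxy)phenyl]-2-methylbutan-2-ol | C=CCOc1c(CO)ccc(O[Si](C(C)C)(C(C)C)C(C)C)c1CCC(C)(C)O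
F4 | step 16 | 4-[3-(bromomethyl)-2-(prop-2-en-1-yloxy)-6-(triisopropylsilyloxy)phenyl]-2-methylbutan-2-ol | C=CCOc1c(CBr)ccc(O[Si](C(C)C)(C(C)C)C(C)C)c1CCC(C)(C)O
F5 | step 16 | (4R)-4-benzyl-3-{(2R)-2-[4-(tert-butyldimethylsilyloxy)-5-(2-methylbut-3-en-2-yl)-2-(triisopropylsilyloxy)phenyl]-3-[3-(3-hydroxy-3-methylbutyl)-2-(prop-2-en-1-yloxy)-4-(triisopropylsilyloxy)phenyl]propanoyl}-1,3-oxazolidin-2-one | C=CC(C)(C)c1cc([C@@H](Cc2ccc(O[Si](C(C)C)(C(C)C)C(C)C)c(CCC(C)(C)O)c2OCC=C)C(=O)N2[C@H](Cc3ccccc3)COC2=O)c(O[Si](C(C)C)(C(C)C)C(C)C)cc1O[Si](C)(C)C(C)(C)C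
F6 | step 16 | (2R)-2-[4-(tert-butyldimethylsilyloxy)-5-(2-methylbut-3-en-2-yl)-2-(triisopropylsilyloxy)phenyl]-3-[3-(3-hydroxy-3-methylbutyl)-2-(prop-2-en-1-yloxy)-4-(triisopropylsilyloxy)phenyl]propan-1-ol | C=CC(C)(C)c1cc([C@H](CO)Cc2ccc(O[Si](C(C)C)(C(C)C)C(C)C)c(CCC(C)(C)O)c2OCC=C)c(O[Si](C(C)C)(C(C)C)C(C)C)cc1O[Si](C)(C)C(C)(C)C
F7 | step 10 | 5-bromo-2,4-dihydroxybenzaldehyde | O=Cc1cc(Br)c(O)cc1O
F8 | step 10 | 5-bromo-4-(tert-butyldimethylsilyloxy)-2-hydroxybenzaldehyde | O=Cc1cc(Br)c(O[Si](C)(C)C(C)(C)C)cc1O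
F9 | step 10 | 5-bromo-4-(tert-butyldimethylsilyloxy)-2-(triisopropylsilyloxy)benzaldehyde | O=Cc1cc(Br)c(O[Si](C)(C)C(C)(C)C)cc1O[Si](C(C)C)(C(C)C)C(C)C
F10 | step 2 | [(2-iodo-1,3-phenylene)bis(oxy)]bis(tert-butyldimethylsilane) | CC(C)(C)[Si](C)(C)Oc1cccc(O[Si](C)(C)C(C)(C)C)c1I
F11 | step 2 | 4-[2,6-bis(tert-butyldimethylsilyloxy)phenyl]-2-methylbut-3-yn-2-ol | CC(C)(O)C#Cc1c(O[Si](C)(C)C(C)(C)C)cccc1O[Si](C)(C)C(C)(C)C
F12 | step 2 | 4-[2,6-bis(tert-butyldimethylsilyloxy)phenyl]-2-methylbutan-2-ol | CC(C)(O)CCc1c(O[Si](C)(C)C(C)(C)C)cccc1O[Si](C)(C)C(C)(C)C
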